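## Retrosynthetic overview

- Locants follow the biphenyl core: C1–C1' is the biaryl bond, C6/C6' carry the CH2CH2Ar bridges, and C3/C3' and C4/C4' carry OH. The last bonds made are C4–O and C4'–O, by a double IBX ortho-oxygenation of the 3,3'-bisphenol. The resulting bis(ortho-quinone) is reduced with Na2S2O4 in the same flask.
- Feature used: the inner rings B/B' carry four free OH groups and the outer rings A/A' carry only OMe. With the C4/C4' oxygens (para to C1–C1') removed, each C3–OH has its para carbon C6 blocked by the bridge. Its ortho carbon C2 is wedged against the biaryl bond, so C4–H is the only open ortho site. The OH/OMe pattern therefore needs no selective demethylation.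
- The bisphenol comes from hydrogenation and hydrogenolysis of a dibenzyl-protected bis-stilbene. This is made by a double Wittig reaction of a biphenyl-2,2'-dicarbaldehyde with the 3-methoxybenzyl ylide.
- The dialdehyde comes from Ullmann homocoupling (C1–C1') of O-benzylated 2-bromo-4-hydroxybenzaldehyde.
- No ring is formed, since all four benzene rings are purchased. The order of construction is C1–C1', two C=C, saturation with debenzylation, then two C–O.

Key step: step 5

Assumption: each ring has only one ortho substituent at the biaryl axis, so the axis rotates freely and the target has no stereo element. The alkene geometry of 6 is erased in step 4 and is drawn unspecified.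

## Route

Step 1
Reactants: 1 2-bromo-4-hydroxybenzaldehyde
Product: 2 4-(benzyloxy)-2-bromobenzaldehyde
Conditions: BnBr, K2CO3, DMF, rt
Reagents that add atoms: benzyl bromide, BrCc1ccccc1
Why: Williamson ether synthesis, in which the acidic para-formyl phenol is deprotonated by K2CO3 and the phenoxide displaces bromide from benzyl bromide (SN2), while the aldehyde and aryl bromide are inert.

Step 2
Reactants: 2 4-(benzyloxy)-2-bromobenzaldehyde (two molecules)
Product: 3 5,5'-bis(benzyloxy)biphenyl-2,2'-dicarbaldehyde
Conditions: activated Cu powder (excess), DMF, 150 °C, Ar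
Reagents that add atoms: none
Why: Classical Ullmann reductive homocoupling, for which ortho-bromobenzaldehydes are established substrates because the ortho formyl group activates the C–Br bond towards copper, and the benzyl ethers tolerate hot DMF.

Step 3
Reactants: 3 5,5'-bis(benzyloxy)biphenyl-2,2'-dicarbaldehyde; 4 (3-methoxybenzyl)triphenylphosphonium chloride (2.4 equiv)
Product: 6 5,5'-bis(benzyloxy)-2,2'-bis[2-(3-methoxyphenyl)ethenyl]biphenyl as a mixture of alkene isomers, via (3-methoxybenzylidene)triphenylphosphorane 5 (not isolated)
Conditions: 4, KOtBu, THF, 0 °C; then 3, 0 °C → rt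
Reagents that add atoms: none
Why: Double Wittig olefination with a preformed semistabilised benzylide on a non-enolisable dialdehyde, where the uncontrolled alkene geometry does not matter because both C=C bonds are saturated in the next step.

Step 4
Reactants: 6 5,5'-bis(benzyloxy)-2,2'-bis[2-(3-methoxyphenyl)ethenyl]biphenyl
Product: 7 6,6'-bis[2-(3-methoxyphenyl)ethyl]biphenyl-3,3'-diol
Conditions: H2 (1 atm), 10% Pd/C, THF/MeOH, rt
Reagents that add atoms: none
Why: Heterogeneous catalytic hydrogenation should saturate both stilbene double bonds and hydrogenolyse both benzylic C–O bonds in one operation, while the aryl methyl ethers have no benzylic C–O bond and stay intact.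

Step 5
Reactants: 7 6,6'-bis[2-(3-methoxyphenyl)ethyl]biphenyl-3,3'-diol
Product: 9 plagilin (6,6'-bis[2-(3-methoxyphenyl)ethyl]biphenyl-3,3',4,4'-tetrol), via bis(ortho-quinone) 8 (not isolated)
Conditions: IBX (2.4 equiv), DMF, 0 °C → rt, dark, N2; then aq. Na2S2O4 (excess), rt
Reagents that add atoms: IBX (2-iodoxybenzoic acid), O=C1OI(=O)(O)c2ccccc12
Why: Each phenolic OH of 7 condenses with the hydroxyl ligand on the pentavalent iodine of IBX with loss of water, the iodyl oxygen shifts inside this aryloxy-iodane to an ortho carbon while iodine drops to the trivalent state, and after rearomatisation the bound catechol monoether expels 2-iodobenzoic acid (monovalent iodine) to leave the ortho-quinone, so one equivalent of IBX per ring makes one C–O bond (C4–O and C4'–O) and 8 should result. The closest known reaction type is the IBX ortho-oxygenation of para-alkylphenols to ortho-quinones with reductive work-up to catechols, so this is established chemistry run twice in one molecule. No ring is closed and no stereocentre is created. The selectivity needed is regiochemical, C4 over C2: the para carbon C6 is blocked by the bridge, and C2 lies in the cleft between the iodine-bearing oxygen and the twisted neighbouring ring with its own ortho arylethyl chain, so the bulky iodane should reach only C4–H. Chemoselectivity follows because the anisole rings A/A' have no OH to bind iodine and IBX attack at benzylic CH2 groups needs heating well above room temperature. Na2S2O4 added to the same flask delivers two electrons per quinone ring, giving the tetrol before the 4-alkyl-ortho-quinone units can tautomerise to quinone methides, and it also destroys surplus IBX.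

## Compound list

1 | 2-bromo-4-hydroxybenzaldehyde | O=Cc1ccc(O)cc1Br | starting material
2 | 4-(benzyloxy)-2-bromobenzaldehyde | O=Cc1ccc(OCc2ccccc2)cc1Br | intermediate
3 | 5,5'-bis(benzyloxy)biphenyl-2,2'-dicarbaldehyde | O=Cc1ccc(OCc2ccccc2)cc1-c1cc(OCc2ccccc2)ccc1C=O | intermediate
4 | (3-methoxybenzyl)triphenylphosphonium chloride | COc1cccc(C[P+](c2ccccc2)(c2ccccc2)c2ccccc2)c1.[Cl-] | starting material
5 | (3-methoxybenzylidene)triphenylphosphorane | COc1cccc(C=P(c2ccccc2)(c2ccccc2)c2ccccc2)c1 | intermediate
6 | 5,5'-bis(benzyloxy)-2,2'-bis[2-(3-methoxyphenyl)ethenyl]biphenyl (alkene isomers, geometry unspecified) | COc1cccc(C=Cc2ccc(OCc3ccccc3)cc2-c2cc(OCc3ccccc3)ccc2C=Cc2cccc(OC)c2)c1 | intermediate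
7 | 6,6'-bis[2-(3-methoxyphenyl)ethyl]biphenyl-3,3'-diol | COc1cccc(CCc2ccc(O)cc2-c2cc(O)ccc2CCc2cccc(OC)c2)c1 | intermediate
8 | 5,5'-bis[2-(3-methoxyphenyl)ethyl]-4,4'-bi(1,2-benzoquinone) | COc1cccc(CCC2=CC(=O)C(=O)C=C2C2=CC(=O)C(=O)C=C2CCc2cccc(OC)c2)c1 | intermediate
9 | plagilin, 6,6'-bis[2-(3-methoxyphenyl)ethyl]biphenyl-3,3',4,4'-tetrol | COc1cccc(CCc2cc(O)c(O)cc2-c2cc(O)c(O)cc2CCc2cccc(OC)c2)c1 | target

Total step count: 5
Longest linear sequence: 5 steps (1 → 2 → 3 → 6 → 7 → 9)

## Steps most likely to fail

**1. Step 5.** Three processes may go wrong:
- Oxygen may be transferred to the crowded ortho carbon C2/C2' in one of the rings.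
- The reaction may stall once the first ring is oxidised and has become electron-poor.
- The 4-alkyl-ortho-quinone units may tautomerise to quinone methides and oligomerise before the reductant is added.

The fallback sets out from 7 and comes back at 9 without passing through a quinone. A double magnesium-mediated ortho-formylation (MgCl2, Et3N, paraformaldehyde, MeCN, reflux) proceeds through a bulky phenoxide–formaldehyde chelate that selects the open ortho carbon. It should give 5,5'-dihydroxy-2,2'-bis[2-(3-methoxyphenyl)ethyl]biphenyl-4,4'-dicarbaldehyde F1. A double Dakin oxidation (H2O2, aq. NaOH, THF, 0 °C → rt, N2, then acid) should replace each formyl group by OH and deliver 9.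

**2. Step 2.** Insertion of copper into the C–Br bond may be sluggish. Hydrodebromination by adventitious proton sources and thermal degradation of the aldehyde at the required temperature are further risks.

The fallback sets out from 2 and comes back at 3, replacing the reductive homocoupling by a palladium-catalysed cross-coupling. Half of 2 is converted by Miyaura borylation (B2pin2, PdCl2(dppf), KOAc, dioxane, 85 °C) into 4-(benzyloxy)-2-(4,4,5,5-tetramethyl-1,3,2-dioxaborolan-2-yl)benzaldehyde F2. This is joined to the other half of 2 by Suzuki–Miyaura coupling (Pd(PPh3)4, aq. K2CO3, DME, 85 °C) to give 3.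

**3. Step 3.** The second olefination may be incomplete, because once the first styryl arm is in place the remaining formyl group sits in a crowded pocket. Separation from the phosphorus by-product may also be laborious.

The fallback sets out from 2 and comes back at 6, with the order of bond formation reversed. Monomer 2 is olefinated with ylide 5 (from 4, KOtBu, THF, 0 °C → rt) to give 4-(benzyloxy)-2-bromo-1-[2-(3-methoxyphenyl)ethenyl]benzene F3. The biaryl bond is then made by reductive homocoupling under zerovalent nickel catalysis (NiBr2(PPh3)2 cat., Zn, Et4NI, THF, 50 °C), which should give 6.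

## Further compounds

F1 | step 5 | 5,5'-dihydroxy-2,2'-bis[2-(3-methoxyphenyl)ethyl]biphenyl-4,4'-dicarbaldehyde | COc1cccc(CCc2cc(C=O)c(O)cc2-c2cc(O)c(C=O)cc2CCc2cccc(OC)c2)c1
F2 | step 2 | 4-(benzyloxy)-2-(4,4,5,5-tetramethyl-1,3,2-dioxaborolan-2-yl)benzaldehyde | O=Cc1ccc(OCc2ccccc2)cc1B1OC(C)(C)C(C)(C)O1
F3 | step 3 | 4-(benzyloxy)-2-bromo-1-[2-(3-methoxyphenyl)ethenyl]benzene (alkene isomers, geometry unspecified) | COc1cccc(C=Cc2ccc(OCc3ccccc3)cc2Br)c1
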